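The retrosynthesis first removes C6–CHO and C8–CHO, then cuts C2–C3 and C4–C4a of the pyran ring (O1, C2, C3, C4, C4a, C8a) together, and last the ketal bond O1–C2. Chroman atoms are unprimed, norbornane atoms primed, and C2 = C2'.
Enabling feature: spiro C2 carries the aryl oxygen O1, so without C3 it is the O-aryl oxocarbenium carbon of 3,3-dimethylnorbornan-2-one. C4 is benzylic on C4a, ortho to O1, and its isobutyl group can be carried as a 2-methylprop-1-enyl group, which makes C4 the end of an allyl cation.
Forward: the norbornane comes intact from (−)-camphene and the benzene ring from 3,5-bis(benzyloxy)phenol, and the two are joined through O1 as a methyl aryl ketal. The pyran ring is the only ring made and closes in one operation, with 4-methylpenta-1,3-diene as the C3–C4 unit.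
Finish: one hydrogenation saturates the side chain and frees both phenols, and a double Vilsmeier–Haack formylation fills C6 and C8.
Stereochemistry: C1' and C4' come from camphene. C2 comes from exo-face C–C bond formation on the bicyclic cation (O1 stays endo). C4 comes from a half-chair closure that keeps C3' and the side chain equatorial, hence cis.

Key step: step 4

Assumption: the enantiomeric purity of the target is that of the camphene batch, so (1S,4R)-(−)-camphene of high optical purity is assumed.

Step 1
Reactants: 1 (1S,4R)-(−)-camphene
Product: 2 (1R,4S)-3,3-dimethylnorbornan-2-one (camphenilone)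
Conditions: O3, CH2Cl2–MeOH, −78 °C; then Me2S, −78 °C → rt
Reagents that add atoms: ozone, [O-][O+]=O
Why: Ozonolysis with reductive work-up cleaves the only C=C bond, the exocyclic methylene, to the ketone, and the bridgehead centres C1' and C4' cannot epimerise.

Step 2
Reactants: 2 (1R,4S)-3,3-dimethylnorbornan-2-one
Product: 3 (1R,4S)-2,2-dimethoxy-3,3-dimethylnorbornane
Conditions: HC(OMe)3, MeOH, TsOH·H2O (cat.), 60 °C; Et3N quench
Reagents that add atoms: trimethyl orthoformate, COC(OC)OC; methanol, CO
Why: Acid-catalysed ketalisation driven by orthoformate as water scavenger serves for camphor-type hindered ketones, and here no enol ether can form because the only α-hydrogen sits on a bridgehead, while the methoxy-stabilised cation has no reason to rearrange.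

Step 3
Reactants: 3 (1R,4S)-2,2-dimethoxy-3,3-dimethylnorbornane; 4 3,5-bis(benzyloxy)phenol
Product: 6 (1R,2S,4S)-2-[3,5-bis(benzyloxy)phenoxy]-2-methoxy-3,3-dimethylnorbornane, via α-chloro ether 5 (not isolated)
Conditions: AcCl, ZnBr2 (cat.), toluene, 0 °C → rt; then 4, NaH, THF–DMF, 0 °C → rt; Et3N-deactivated SiO2
Reagents that add atoms: acetyl chloride, CC(=O)Cl (supplies the chlorine of 5; no atom of it stays in 6)
Why: Zinc-catalysed exchange of a ketal with an acid chloride gives the α-chloro ether, which cannot lose HCl, and O-alkylation of a sodium phenoxide by an α-chloro ether (the reaction behind MOM ethers and aryl methyl acetals) builds the acid-labile mixed ketal under basic conditions; exo capture of the ion pair should place the aryloxy group exo, a centre that step 4 erases in any case.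

Step 4
Reactants: 6 (1R,2S,4S)-2-[3,5-bis(benzyloxy)phenoxy]-2-methoxy-3,3-dimethylnorbornane; 7 4-methylpenta-1,3-diene
Product: 10 (1'R,2R,4R,4'S)-5,7-bis(benzyloxy)-3',3'-dimethyl-4-(2-methylprop-1-enyl)spiro[chromane-2,2'-norbornane], via aryl oxocarbenium ion 8 (not isolated), via dimethylallyl cation 9 (not isolated)
Conditions: SnCl4, 2,6-di-tert-butyl-4-methylpyridine, 7 (5 equiv), CH2Cl2, slow addition of 6, −78 → −40 °C; aq. NaHCO3
Reagents that add atoms: none
Why: Proposed new method: SnCl4 binds the more basic and less shielded methoxy oxygen of 6 and removes it for good as SnCl3(OMe), which leaves ion 8, a cation that has no removable α-hydrogen (the only one sits on bridgehead C1') and, being oxygen-stabilised, gains nothing from a Wagner–Meerwein or Nametkin shift; the unsubstituted CH2 terminus of 7 adds to C2 (Prins-type step, bond C2–C3) to give dimethylallyl cation 9, the arene carbon ortho to O1 and para to a benzyloxy group attacks its secondary terminus C4 (bond C4–C4a), and the hindered pyridine takes up the proton. The closest known reaction type is the SnCl4-promoted oxa-Povarov reaction, the formal [4+2] annulation of aldehyde-derived aryl methyl acetals with alkenes and dienes, and what is new is a fully substituted, ketone-derived aryl oxocarbenium carbon flanked by a quaternary centre. The pyran ring closes by a 6-exo-trig cationic Friedel–Crafts cyclisation in which the remaining C=C of the allyl cation stays outside the ring, closure at the tertiary terminus being excluded because it would need an eight-membered ring holding an E-alkene. C2 is set by attack of the diene on the exo face of 8, the face that hydride and organometallic reagents also choose on this ketone because the C5'–C6' bridge and the endo methyl group screen the endo face, so that C3 ends up exo and O1 endo (2R). C4 is set in the closure, which should run through the half-chair that places quaternary C3' equatorial and bridgehead C1' axial on C2 and the alkenyl group pseudo-equatorial on C4, hence cis to C3' (4R). The step needs methoxide rather than aryloxide to leave, the diene rather than a second arene to reach C2, and no regiochemical choice on the ring: the first rests on the Lewis acid, the second on the excess of 7, the slow addition of 6 and the greater steric demand of arene attack at a neopentyl-type centre, and the third on the two ortho positions being equivalent by symmetry.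

Step 5
Reactants: 10 (1'R,2R,4R,4'S)-5,7-bis(benzyloxy)-3',3'-dimethyl-4-(2-methylprop-1-enyl)spiro[chromane-2,2'-norbornane]
Product: 11 (1'R,2R,4S,4'S)-3',3'-dimethyl-4-(2-methylpropyl)spiro[chromane-2,2'-norbornane]-5,7-diol
Conditions: H2 (4 atm), Pd(OH)2/C, EtOAc–EtOH, rt
Reagents that add atoms: none
Why: Heterogeneous hydrogenation saturates the trisubstituted side-chain alkene and hydrogenolyses both aryl benzyl ethers in one operation without forming a stereocentre (the C4 descriptor changes only through the priority rules), and double-bond migration to the exocyclic C4 position, the one process that could erase C4, is disfavoured by allylic strain against the C5 oxygen substituent and by an ample hydrogen supply.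

Step 6
Reactants: 11 (1'R,2R,4S,4'S)-3',3'-dimethyl-4-(2-methylpropyl)spiro[chromane-2,2'-norbornane]-5,7-diol
Product: 13 (1'R,2R,4S,4'S)-5,7-dihydroxy-3',3'-dimethyl-4-(2-methylpropyl)spiro[chromane-2,2'-norbornane]-6,8-dicarbaldehyde (CNP0150011.1), via bis(iminium) ion 12 (not isolated)
Conditions: POCl3 (excess), DMF, EtOAc, 0 °C → rt; then H2O, rt
Reagents that add atoms: N,N-dimethylformamide, CN(C)C=O; water, O
Why: In this double Vilsmeier–Haack formylation C6 and C8 are the only free ring positions, each activated by three oxygen donors, and a free ortho-hydroxyl lets the first iminium group relax to a neutral vinylogous amide so that the ring stays nucleophilic enough for the second attack, as in the conversion of phloroglucinol into its dialdehyde, while the mild medium leaves the tertiary C2–O1 ether, C2 and C4 untouched.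

Compound list
1 | (1S,4R)-(−)-camphene | C=C2[C@@H]1CC[C@@H](C1)C2(C)C | starting material
2 | (1R,4S)-3,3-dimethylnorbornan-2-one (camphenilone) | O=C2[C@@H]1CC[C@@H](C1)C2(C)C | intermediate
3 | (1R,4S)-2,2-dimethoxy-3,3-dimethylnorbornane | COC2(OC)[C@@H]1CC[C@@H](C1)C2(C)C | intermediate
4 | 3,5-bis(benzyloxy)phenol | Oc1cc(OCc2ccccc2)cc(OCc2ccccc2)c1 | starting material
5 | (1R,4S)-2-chloro-2-methoxy-3,3-dimethylnorbornane (C2 epimers interconvert through the ion pair) | COC2(Cl)[C@@H]1CC[C@@H](C1)C2(C)C | intermediate
6 | (1R,2S,4S)-2-[3,5-bis(benzyloxy)phenoxy]-2-methoxy-3,3-dimethylnorbornane (aryloxy exo, methoxy endo) | CO[C@]2(Oc3cc(OCc4ccccc4)cc(OCc4ccccc4)c3)[C@@H]1CC[C@@H](C1)C2(C)C | intermediate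
7 | 4-methylpenta-1,3-diene | C=CC=C(C)C | starting material
8 | O-[3,5-bis(benzyloxy)phenyl] oxocarbenium ion of (1R,4S)-3,3-dimethylnorbornan-2-one (counter-ion omitted) | [O+](c3cc(OCc4ccccc4)cc(OCc4ccccc4)c3)=C2[C@@H]1CC[C@@H](C1)C2(C)C | intermediate
9 | (1R,2R,4S)-2-endo-aryloxy-2-exo-(4-methylpent-3-en-2-ylium-1-yl)-3,3-dimethylnorbornane (counter-ion omitted) | CC(C)=C[CH+]C[C@@]2(Oc3cc(OCc4ccccc4)cc(OCc4ccccc4)c3)[C@@H]1CC[C@@H](C1)C2(C)C | intermediate
10 | (1'R,2R,4R,4'S)-5,7-bis(benzyloxy)-3',3'-dimethyl-4-(2-methylprop-1-enyl)spiro[chromane-2,2'-norbornane] | CC(C)=C[C@H]1C[C@@]2(Oc3cc(OCc4ccccc4)cc(OCc4ccccc4)c31)[C@@H]1CC[C@@H](C1)C2(C)C | intermediate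
11 | (1'R,2R,4S,4'S)-3',3'-dimethyl-4-(2-methylpropyl)spiro[chromane-2,2'-norbornane]-5,7-diol | CC(C)C[C@H]1C[C@@]2(Oc3cc(O)cc(O)c31)[C@@H]1CC[C@@H](C1)C2(C)C | intermediate
12 | 6,8-bis(dimethyliminiomethyl) derivative of 11 (counter-ions omitted) | CC(C)C[C@H]1C[C@@]2(Oc3c(C=[N+](C)C)c(O)c(C=[N+](C)C)c(O)c31)[C@@H]1CC[C@@H](C1)C2(C)C | intermediate
13 | (1'R,2R,4S,4'S)-5,7-dihydroxy-3',3'-dimethyl-4-(2-methylpropyl)spiro[chromane-2,2'-norbornane]-6,8-dicarbaldehyde | CC(C)C[C@H]1C[C@@]2(Oc3c(C=O)c(O)c(C=O)c(O)c31)[C@@H]1CC[C@@H](C1)C2(C)C | target

Total step count: 6. Longest linear sequence: 6 steps (1 → 2 → 3 → 6 → 10 → 11 → 13).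

Steps most likely to fail

Step 4. Several processes could compete:
- Ionisation could proceed by loss of aryloxide instead of methoxide.
- C–C bond formation at the crowded cationic carbon could be so slow that cationic oligomerisation of the diene, intermolecular arylation or benzyl migration takes over.
- Facial selectivity in the closure at C4 could be poor.

The fallback uses known chemistry, sets out from 1 and rejoins the route at 13. Phloroglucinol would be formylated twice (POCl3, DMF) to 2,4,6-trihydroxybenzene-1,3-dicarbaldehyde F1. Heating F1 with 3-methylbutanal and 1 (NaOAc, AcOH, 80 °C) should give, by Knoevenagel condensation, the ortho-quinone methide 2,4-dihydroxy-5-(3-methylbutylidene)-6-oxocyclohexa-1,3-diene-1,3-dicarbaldehyde F2. The exocyclic alkene of 1 traps F2 in an inverse-demand oxa-Diels–Alder reaction, with oxygen bonding to the more substituted carbon. This cascade is established for adducts of formyl-phloroglucinols with terpenes. It forms O1–C2 and C3–C4 instead of C2–C3 and C4–C4a, and would deliver 13 together with spiro and C4 isomers that must be separated by chromatography.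

Step 3. The chloro ether could collapse to the ketone through chloride attack on its O-methyl group, the methyl group could be transferred to the phenoxide, or substitution at the crowded centre could be too slow. The fallback sets out from 3 and 4 and rejoins the route at 6. Phenol 4 would be silylated (TMSCl, Et3N, CH2Cl2) to [3,5-bis(benzyloxy)phenoxy]trimethylsilane F3. F3 would then be exchanged with 3 under catalytic TMSOTf (CH2Cl2, −78 → −30 °C, pyridine quench). In this silyl ether/ketal exchange a neutral oxygen nucleophile captures the methoxycarbenium ion, and neither chloride nor phenoxide is present to dealkylate it.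

Step 6. The reaction could stall after the first formylation, formylate oxygen persistently, or open the tertiary C2–O1 ether under acid once the ring bears acceptor groups. The fallback replaces electrophilic substitution by halogen–metal exchange on the protected series. It sets out from 10 and rejoins the route at 13.
- Selective alkene hydrogenation (H2, Pd/C poisoned with pyridine, EtOAc) would give (1'R,2R,4S,4'S)-5,7-bis(benzyloxy)-3',3'-dimethyl-4-(2-methylpropyl)spiro[chromane-2,2'-norbornane] F4.
- NBS (2 equiv, MeCN, 0 °C) would give its 6,8-dibromide F5.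
- Double bromine–lithium exchange and a DMF quench (t-BuLi, THF, −78 °C) would give the 5,7-bis(benzyloxy)-6,8-dicarbaldehyde F6.
- BCl3 with pentamethylbenzene as cation scavenger (CH2Cl2, −78 °C) would remove both benzyl groups to give 13.

Further compounds
F1 | step 4 | 2,4,6-trihydroxybenzene-1,3-dicarbaldehyde | O=Cc1c(O)cc(O)c(C=O)c1O
F2 | step 4 | 2,4-dihydroxy-5-(3-methylbutylidene)-6-oxocyclohexa-1,3-diene-1,3-dicarbaldehyde (transient, alkene geometry not fixed) | O=C1C(C=O)=C(O)C(C=O)=C(O)C1=CCC(C)C
F3 | step 3 | [3,5-bis(benzyloxy)phenoxy]trimethylsilane | C[Si](C)(C)Oc1cc(OCc2ccccc2)cc(OCc2ccccc2)c1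
F4 | step 6 | (1'R,2R,4S,4'S)-5,7-bis(benzyloxy)-3',3'-dimethyl-4-(2-methylpropyl)spiro[chromane-2,2'-norbornane] | CC(C)C[C@H]1C[C@@]2(Oc3cc(OCc4ccccc4)cc(OCc4ccccc4)c31)[C@@H]1CC[C@@H](C1)C2(C)C
F5 | step 6 | (1'R,2R,4S,4'S)-5,7-bis(benzyloxy)-6,8-dibromo-3',3'-dimethyl-4-(2-methylpropyl)spiro[chromane-2,2'-norbornane] | CC(C)C[C@H]1C[C@@]2(Oc3c(Br)c(OCc4ccccc4)c(Br)c(OCc4ccccc4)c31)[C@@H]1CC[C@@H](C1)C2(C)C
F6 | step 6 | (1'R,2R,4S,4'S)-5,7-bis(benzyloxy)-3',3'-dimethyl-4-(2-methylpropyl)spiro[chromane-2,2'-norbornane]-6,8-dicarbaldehyde | CC(C)C[C@H]1C[C@@]2(Oc3c(C=O)c(OCc4ccccc4)c(C=O)c(OCc4ccccc4)c31)[C@@H]1CC[C@@H](C1)C2(C)C
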